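**Strategy.** The dimer is cut at the C4–C6 interflavan bond into two mirror-image all-cis flavan-3,4-diols, each traced back to a 2-aryl-2H-chromene. Everything rests on closing ring C of the lower unit between C3 and C4 by ring-closing metathesis: the cis-diol on C3 and C4 is the trace of a C3=C4 alkene, so the precursor is a diene whose vinyl groups, on C2 and on C4a of ring A, are tied through the O1 aryl ether made by iridium-catalysed asymmetric allylic etherification. One operation builds ring C and leaves C2 untouched; Woodward cis-hydroxylation then puts both hydroxyls on the aryl face. The upper unit, made likewise, is inverted at C3 after coupling.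

Key step: step 9

Remark: flavan numbering is used; α/β are the faces of ring C as in flavanoid names (a 2R aryl group is α); oritin is (2R,3S)-7,8,4'-trihydroxyflavan-3-ol, epioritin its 2R,3R isomer, ent the mirror image; the target is ent-oritin-(4α→6)-epioritin-4α-ol. The lithium aryloxide 9 is prepared once, isolated, and divided between the two enantiomeric series.

**Step 1**
Reactants: 1 2,3,4-trihydroxybenzaldehyde
Product: 2 2,3,4-tris(benzyloxy)benzaldehyde
Conditions: BnBr (3.5 equiv), K2CO3 (4 equiv), DMF, 60 °C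
Reagents that add atoms: benzyl bromide, BrCc1ccccc1
Why: Williamson ether synthesis on all three phenoxides; benzyl ethers survive every later step and leave by hydrogenolysis at the end.

**Step 2**
Reactants: 2 2,3,4-tris(benzyloxy)benzaldehyde
Product: 3 3,4-bis(benzyloxy)-2-hydroxybenzaldehyde
Conditions: MgBr2·OEt2 (1.5 equiv), toluene/Et2O, 80 °C
Reagents that add atoms: none
Why: Chelation-directed ether cleavage: magnesium bridges the formyl oxygen and the ortho ether oxygen, so bromide should remove only the benzyl group next to the aldehyde.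

**Step 3**
Reactants: 3 3,4-bis(benzyloxy)-2-hydroxybenzaldehyde
Product: 4 2,3-bis(benzyloxy)-6-ethenylphenol
Conditions: Ph3PCH3Br (2.5 equiv), KOtBu (2.5 equiv), THF, 0 °C → 20 °C
Reagents that add atoms: methyltriphenylphosphonium bromide, C[P+](c1ccccc1)(c1ccccc1)c1ccccc1.[Br-]
Why: Wittig methylenation; one equivalent of ylide is spent on the phenol and the phenoxide aldehyde still condenses with the second.

**Step 4**
Reactants: 5 4-(benzyloxy)benzaldehyde
Product: 6 ethyl (2E)-3-[4-(benzyloxy)phenyl]prop-2-enoate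
Conditions: Ph3P=CHCO2Et (1.2 equiv), toluene, 90 °C
Reagents that add atoms: ethyl (triphenylphosphoranylidene)acetate, CCOC(=O)C=P(c1ccccc1)(c1ccccc1)c1ccccc1
Why: Wittig olefination with a stabilised ylide, which should give the E cinnamate.

**Step 5**
Reactants: 6 ethyl (2E)-3-[4-(benzyloxy)phenyl]prop-2-enoate
Product: 7 (2E)-3-[4-(benzyloxy)phenyl]prop-2-en-1-ol
Conditions: i-Bu2AlH (2.5 equiv), CH2Cl2, −78 °C
Reagents that add atoms: none
Why: 1,2-Reduction of the conjugated ester by the aluminium hydride at low temperature should leave the alkene untouched.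

**Step 6**
Reactants: 7 (2E)-3-[4-(benzyloxy)phenyl]prop-2-en-1-ol
Product: 8 (2E)-3-[4-(benzyloxy)phenyl]prop-2-en-1-yl methyl carbonate
Conditions: ClCO2Me (1.5 equiv), pyridine (2 equiv), CH2Cl2, 0 °C
Reagents that add atoms: methyl chloroformate, COC(=O)Cl
Why: Acylation of the primary alcohol installs the carbonate leaving group needed to form the allyliridium complex.

**Step 7**
Reactants: 4 2,3-bis(benzyloxy)-6-ethenylphenol
Product: 9 lithium 2,3-bis(benzyloxy)-6-ethenylphenolate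
Conditions: LiN(SiMe3)2 (1.0 equiv), THF, 0 °C; evaporation, trituration with pentane, solid stored under argon
Reagents that add atoms: lithium bis(trimethylsilyl)amide, [Li+].C[Si](C)(C)[N-][Si](C)(C)C
Why: Acid–base reaction in which the strongly basic silylamide deprotonates the phenol completely and the volatile amine is removed in vacuum, leaving the salt-free lithium aryloxide that serves as the nucleophile in both allylic etherifications.

**Step 8**
Reactants: 9 lithium 2,3-bis(benzyloxy)-6-ethenylphenolate; 8 (2E)-3-[4-(benzyloxy)phenyl]prop-2-en-1-yl methyl carbonate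
Product: 10 1-(benzyloxy)-4-{(1S)-1-[2,3-bis(benzyloxy)-6-ethenylphenoxy]prop-2-en-1-yl}benzene
Conditions: [Ir(cod)Cl]2 (2 mol%), O,O'-(1,1'-binaphthalene-2,2'-diyl) N,N-bis(1-phenylethyl)phosphoramidite (4 mol%, the antipode that gives the S ether), THF, 25 → 50 °C
Reagents that add atoms: none
Why: Iridium-catalysed asymmetric allylic etherification: the aryloxide attacks the aryl-substituted terminus of the allyliridium complex (branched ether) and the chiral phosphoramidite sets the stereocentre that becomes C2 of the lower unit (S here, 2R once C3 carries oxygen).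

**Step 9**
Reactants: 10 1-(benzyloxy)-4-{(1S)-1-[2,3-bis(benzyloxy)-6-ethenylphenoxy]prop-2-en-1-yl}benzene
Product: 11 (2S)-7,8-bis(benzyloxy)-2-[4-(benzyloxy)phenyl]-2H-chromene
Conditions: second-generation Grubbs catalyst RuCl2(=CHPh)(PCy3)(SIMes) (3 mol%), CH2Cl2 (0.01 M), 40 °C, dark
Reagents that add atoms: none
Why: Ring-closing olefin metathesis: the ruthenium benzylidene exchanges at the more accessible allylic vinyl group, the new carbene adds to the vinyl group on ring A in a [2+2] step, and the ruthenacyclobutane collapses by retro-[2+2] to the C3=C4 double bond and ethene, whose loss drives the reaction. The closest known reaction type is the metathesis closure of 2-vinylphenyl allyl ethers to 2H-chromenes. The one ring closed is the six-membered pyran ring C, closed between C3 and C4, with an endocyclic and necessarily cis alkene. No stereocentre is created; C2, set in step 8, takes no part in bond breaking and keeps its configuration. The step needs ring closure to beat intermolecular metathesis, which high dilution and the ortho O1 tether secure. It also needs no double-bond migration and no light-induced electrocyclic opening of the 2H-chromene (which would racemise C2), which the mild temperature and exclusion of light secure.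

**Step 10**
Reactants: 11 (2S)-7,8-bis(benzyloxy)-2-[4-(benzyloxy)phenyl]-2H-chromene
Product: 13 (2R,3R,4R)-7,8-bis(benzyloxy)-2-[4-(benzyloxy)phenyl]-4-hydroxychroman-3-yl acetate, via trans-iodoacetate 12 (not isolated)
Conditions: I2 (1.05 equiv), AgOAc (2.2 equiv), AcOH, 20 °C, dark; then H2O (excess), 20 → 45 °C
Reagents that add atoms: silver acetate, CC(=O)[O-].[Ag+]; water, O
Why: Woodward cis-hydroxylation: iodine adds to C3 on the face away from the 2-aryl group, acetate enters benzylic C4 on the aryl face, silver-assisted displacement of iodide by the neighbouring acetate inverts C3, and water opens the bridged acetoxonium ion, so the 2-aryl group should direct both oxygens to its own face (3R,4R, all-cis).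

**Step 11**
Reactants: 13 (2R,3R,4R)-7,8-bis(benzyloxy)-2-[4-(benzyloxy)phenyl]-4-hydroxychroman-3-yl acetate
Product: 14 (2R,3S,4R)-7,8-bis(benzyloxy)-2-[4-(benzyloxy)phenyl]chromane-3,4-diyl diacetate (all-cis)
Conditions: Ac2O (3 equiv), pyridine, DMAP (cat.), CH2Cl2, 0 → 20 °C
Reagents that add atoms: acetic anhydride, CC(=O)OC(C)=O
Why: Acyl transfer masks both hydroxyls of the lower unit so that only the upper 3-hydroxyl is free for oxidation later, and it converges any migrated 4-acetate isomer of 13 to one compound.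

**Step 12**
Reactants: 9 lithium 2,3-bis(benzyloxy)-6-ethenylphenolate (second portion); 8 (2E)-3-[4-(benzyloxy)phenyl]prop-2-en-1-yl methyl carbonate
Product: 15 1-(benzyloxy)-4-{(1R)-1-[2,3-bis(benzyloxy)-6-ethenylphenoxy]prop-2-en-1-yl}benzene
Conditions: [Ir(cod)Cl]2 (2 mol%), the mirror-image phosphoramidite ligand of step 8 (4 mol%), THF, 25 → 50 °C
Reagents that add atoms: none
Why: The same iridium-catalysed asymmetric allylic etherification with the antipodal ligand sets the stereocentre that becomes C2 (2S) of the upper unit.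

**Step 13**
Reactants: 15 1-(benzyloxy)-4-{(1R)-1-[2,3-bis(benzyloxy)-6-ethenylphenoxy]prop-2-en-1-yl}benzene
Product: 16 (2R)-7,8-bis(benzyloxy)-2-[4-(benzyloxy)phenyl]-2H-chromene
Conditions: second-generation Grubbs catalyst RuCl2(=CHPh)(PCy3)(SIMes) (3 mol%), CH2Cl2 (0.01 M), 40 °C, dark
Reagents that add atoms: none
Why: Ring-closing metathesis as in step 9, in the mirror-image series, closes ring C of the upper unit between C3 and C4 without touching C2.

**Step 14**
Reactants: 16 (2R)-7,8-bis(benzyloxy)-2-[4-(benzyloxy)phenyl]-2H-chromene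
Product: 18 (2S,3S,4S)-7,8-bis(benzyloxy)-2-[4-(benzyloxy)phenyl]-4-hydroxychroman-3-yl acetate, via trans-iodoacetate 17 (not isolated)
Conditions: I2 (1.05 equiv), AgOAc (2.2 equiv), AcOH, 20 °C, dark; then H2O (excess), 20 → 45 °C
Reagents that add atoms: silver acetate, CC(=O)[O-].[Ag+]; water, O
Why: Woodward cis-hydroxylation as in step 10 should place both oxygens on the face of the 2-aryl group (3S,4S), which gives the 2,3-cis arrangement needed to steer the coupling in step 17.

**Step 15**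
Reactants: 18 (2S,3S,4S)-7,8-bis(benzyloxy)-2-[4-(benzyloxy)phenyl]-4-hydroxychroman-3-yl acetate
Product: 19 (2S,3S,4S)-7,8-bis(benzyloxy)-2-[4-(benzyloxy)phenyl]chromane-3,4-diol (all-cis)
Conditions: K2CO3 (0.2 equiv), MeOH/THF, 0 °C
Reagents that add atoms: none
Why: Base-catalysed transesterification to methanol removes the acetate without epimerisation.

**Step 16**
Reactants: 19 (2S,3S,4S)-7,8-bis(benzyloxy)-2-[4-(benzyloxy)phenyl]chromane-3,4-diol
Product: 20 (2S,3R,4R)-4-(benzylsulfanyl)-7,8-bis(benzyloxy)-2-[4-(benzyloxy)phenyl]chroman-3-ol (3-OH cis to the aryl group, sulfur trans to both)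
Conditions: BnSH (4 equiv), Sc(OTf)3 (10 mol%), CH2Cl2, −20 → 0 °C
Reagents that add atoms: phenylmethanethiol, SCc1ccccc1
Why: Acid-catalysed thiolysis (SN1 at benzylic C4 through the 7-alkoxy-stabilised flavan-4-yl cation) should add the thiol trans to the axial 3-hydroxyl; the C4 configuration is of no consequence because C4 is ionised again in step 17.

**Step 17**
Reactants: 20 (2S,3R,4R)-4-(benzylsulfanyl)-7,8-bis(benzyloxy)-2-[4-(benzyloxy)phenyl]chroman-3-ol; 14 (2R,3S,4R)-7,8-bis(benzyloxy)-2-[4-(benzyloxy)phenyl]chromane-3,4-diyl diacetate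
Product: 21 hexa-O-benzyl ent-epioritin-(4α→6)-epioritin-4α-ol with the lower 3,4-diol as diacetate (upper unit 2S,3S, free 3-OH, C4–C6 bond trans to the 3-OH and to the 2-aryl group)
Conditions: AgBF4 (2.5 equiv), 14 (3 equiv, excess recovered), THF, 0 °C
Reagents that add atoms: none
Why: Thiophilic activation of the thioether gives the flavan-4-yl cation, which alkylates C6 of 14 (para to O1, ortho to the 7-benzyloxy group) in a Friedel–Crafts reaction; attack trans to the axial 3-hydroxyl of the 2,3-cis cation sets the new C4 stereocentre (4α), and the acetates of 14 are not ionised by the soft Lewis acid.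

**Step 18**
Reactants: 21 hexa-O-benzyl ent-epioritin-(4α→6)-epioritin-4α-ol lower-unit diacetate
Product: 22 the corresponding upper-unit flavan-3-one (2S, 4α-aryl, C3 ketone), lower unit unchanged
Conditions: Dess–Martin periodinane (1.5 equiv), CH2Cl2, 0 → 20 °C
Reagents that add atoms: none
Why: Dess–Martin oxidation of the only free hydroxyl under near-neutral conditions should give the 4-arylflavan-3-one without enolisation toward C2 or C4.

**Step 19**
Reactants: 22 upper-unit flavan-3-one dimer diacetate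
Product: 23 hexa-O-benzyl ent-oritin-(4α→6)-epioritin-4α-ol with the lower 3,4-diol as diacetate (upper unit 2S,3R, 3-OH trans to the 2-aryl group and cis to the C4–C6 bond)
Conditions: NaBH4 (1.5 equiv), CeCl3·7H2O (1.5 equiv), THF/MeOH, −78 °C
Reagents that add atoms: none
Why: Luche reduction: the pseudo-axial 4-aryl substituent shields the α face, so hydride should add axially from the β face and give the equatorial 3α-alcohol (3R), while the low basicity and temperature protect C2 and C4 from epimerisation.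

**Step 20**
Reactants: 23 hexa-O-benzyl ent-oritin-(4α→6)-epioritin-4α-ol lower-unit diacetate
Product: 24 hexa-O-benzyl ent-oritin-(4α→6)-epioritin-4α-ol (upper 3-OH and lower 3,4-diol free)
Conditions: K2CO3 (0.5 equiv), MeOH/THF, 20 °C
Reagents that add atoms: none
Why: Base-catalysed methanolysis removes both acetates; no stereocentre is enolisable or ionisable under these conditions.

**Step 21**
Reactants: 24 hexa-O-benzyl ent-oritin-(4α→6)-epioritin-4α-ol
Product: 25 ent-oritin-(4α→6)-epioritin-4α-ol (target)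
Conditions: H2 (1 atm), Pd(OH)2/C, THF/MeOH, 20 °C
Reagents that add atoms: none
Why: Hydrogenolysis of the six aryl benzyl ethers under neutral conditions, which are far more labile than the benzylic C4 hydroxyl and the interflavan bond.

**Compound list**
1 | 2,3,4-trihydroxybenzaldehyde | O=Cc1ccc(O)c(O)c1O | starting material
2 | 2,3,4-tris(benzyloxy)benzaldehyde | O=Cc1ccc(OCc2ccccc2)c(OCc2ccccc2)c1OCc1ccccc1 | intermediate
3 | 3,4-bis(benzyloxy)-2-hydroxybenzaldehyde | O=Cc1ccc(OCc2ccccc2)c(OCc2ccccc2)c1O | intermediate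
4 | 2,3-bis(benzyloxy)-6-ethenylphenol | C=Cc1ccc(OCc2ccccc2)c(OCc2ccccc2)c1O | intermediate
5 | 4-(benzyloxy)benzaldehyde | O=Cc1ccc(OCc2ccccc2)cc1 | starting material
6 | ethyl (2E)-3-[4-(benzyloxy)phenyl]prop-2-enoate | CCOC(=O)/C=C/c1ccc(OCc2ccccc2)cc1 | intermediate
7 | (2E)-3-[4-(benzyloxy)phenyl]prop-2-en-1-ol | OC/C=C/c1ccc(OCc2ccccc2)cc1 | intermediate
8 | (2E)-3-[4-(benzyloxy)phenyl]prop-2-en-1-yl methyl carbonate | COC(=O)OC/C=C/c1ccc(OCc2ccccc2)cc1 | intermediate
9 | lithium 2,3-bis(benzyloxy)-6-ethenylphenolate | [Li+].[O-]c1c(C=C)ccc(OCc2ccccc2)c1OCc1ccccc1 | intermediate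
10 | 1-(benzyloxy)-4-{(1S)-1-[2,3-bis(benzyloxy)-6-ethenylphenoxy]prop-2-en-1-yl}benzene | C(c1ccccc1)Oc1ccc([C@H](C=C)Oc2c(C=C)ccc(OCc3ccccc3)c2OCc2ccccc2)cc1 | intermediate
11 | (2S)-7,8-bis(benzyloxy)-2-[4-(benzyloxy)phenyl]-2H-chromene | C(c1ccccc1)Oc1ccc([C@H]2Oc3c(ccc(OCc4ccccc4)c3OCc3ccccc3)C=C2)cc1 | intermediate
12 | (2R,3R,4R)-7,8-bis(benzyloxy)-2-[4-(benzyloxy)phenyl]-3-iodochroman-4-yl acetate (iodine trans to the aryl group and to the acetate) | C(c1ccccc1)Oc1ccc([C@H]2Oc3c(ccc(OCc4ccccc4)c3OCc3ccccc3)[C@@H](OC(C)=O)[C@@H]2I)cc1 | intermediate (not isolated)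
13 | (2R,3R,4R)-7,8-bis(benzyloxy)-2-[4-(benzyloxy)phenyl]-4-hydroxychroman-3-yl acetate (all-cis) | C(c1ccccc1)Oc1ccc([C@H]2Oc3c(ccc(OCc4ccccc4)c3OCc3ccccc3)[C@@H](O)[C@H]2OC(C)=O)cc1 | intermediate
14 | (2R,3S,4R)-7,8-bis(benzyloxy)-2-[4-(benzyloxy)phenyl]chromane-3,4-diyl diacetate (all-cis) | C(c1ccccc1)Oc1ccc([C@H]2Oc3c(ccc(OCc4ccccc4)c3OCc3ccccc3)[C@@H](OC(C)=O)[C@H]2OC(C)=O)cc1 | intermediate
15 | 1-(benzyloxy)-4-{(1R)-1-[2,3-bis(benzyloxy)-6-ethenylphenoxy]prop-2-en-1-yl}benzene | C(c1ccccc1)Oc1ccc([C@@H](C=C)Oc2c(C=C)ccc(OCc3ccccc3)c2OCc2ccccc2)cc1 | intermediate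
16 | (2R)-7,8-bis(benzyloxy)-2-[4-(benzyloxy)phenyl]-2H-chromene | C(c1ccccc1)Oc1ccc([C@@H]2Oc3c(ccc(OCc4ccccc4)c3OCc3ccccc3)C=C2)cc1 | intermediate
17 | (2S,3S,4S)-7,8-bis(benzyloxy)-2-[4-(benzyloxy)phenyl]-3-iodochroman-4-yl acetate (iodine trans to the aryl group and to the acetate) | C(c1ccccc1)Oc1ccc([C@@H]2Oc3c(ccc(OCc4ccccc4)c3OCc3ccccc3)[C@H](OC(C)=O)[C@H]2I)cc1 | intermediate (not isolated)
18 | (2S,3S,4S)-7,8-bis(benzyloxy)-2-[4-(benzyloxy)phenyl]-4-hydroxychroman-3-yl acetate (all-cis) | C(c1ccccc1)Oc1ccc([C@@H]2Oc3c(ccc(OCc4ccccc4)c3OCc3ccccc3)[C@H](O)[C@@H]2OC(C)=O)cc1 | intermediate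
19 | (2S,3S,4S)-7,8-bis(benzyloxy)-2-[4-(benzyloxy)phenyl]chromane-3,4-diol (all-cis) | C(c1ccccc1)Oc1ccc([C@@H]2Oc3c(ccc(OCc4ccccc4)c3OCc3ccccc3)[C@H](O)[C@@H]2O)cc1 | intermediate
20 | (2S,3R,4R)-4-(benzylsulfanyl)-7,8-bis(benzyloxy)-2-[4-(benzyloxy)phenyl]chroman-3-ol | C(c1ccccc1)Oc1ccc([C@@H]2Oc3c(ccc(OCc4ccccc4)c3OCc3ccccc3)[C@@H](SCc3ccccc3)[C@@H]2O)cc1 | intermediate
21 | (2R,3S,4R)-7,8-bis(benzyloxy)-6-{(2S,3S,4S)-7,8-bis(benzyloxy)-2-[4-(benzyloxy)phenyl]-3-hydroxychroman-4-yl}-2-[4-(benzyloxy)phenyl]chromane-3,4-diyl diacetate | C(c1ccccc1)Oc1ccc([C@H]2Oc3c(cc([C@@H]4c5ccc(OCc6ccccc6)c(OCc6ccccc6)c5O[C@@H](c5ccc(OCc6ccccc6)cc5)[C@H]4O)c(OCc4ccccc4)c3OCc3ccccc3)[C@@H](OC(C)=O)[C@H]2OC(C)=O)cc1 | intermediate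
22 | (2R,3S,4R)-7,8-bis(benzyloxy)-6-{(2S,4S)-7,8-bis(benzyloxy)-2-[4-(benzyloxy)phenyl]-3-oxochroman-4-yl}-2-[4-(benzyloxy)phenyl]chromane-3,4-diyl diacetate | C(c1ccccc1)Oc1ccc([C@H]2Oc3c(cc([C@@H]4c5ccc(OCc6ccccc6)c(OCc6ccccc6)c5O[C@@H](c5ccc(OCc6ccccc6)cc5)C4=O)c(OCc4ccccc4)c3OCc3ccccc3)[C@@H](OC(C)=O)[C@H]2OC(C)=O)cc1 | intermediate
23 | (2R,3S,4R)-7,8-bis(benzyloxy)-6-{(2S,3R,4S)-7,8-bis(benzyloxy)-2-[4-(benzyloxy)phenyl]-3-hydroxychroman-4-yl}-2-[4-(benzyloxy)phenyl]chromane-3,4-diyl diacetate | C(c1ccccc1)Oc1ccc([C@H]2Oc3c(cc([C@@H]4c5ccc(OCc6ccccc6)c(OCc6ccccc6)c5O[C@@H](c5ccc(OCc6ccccc6)cc5)[C@@H]4O)c(OCc4ccccc4)c3OCc3ccccc3)[C@@H](OC(C)=O)[C@H]2OC(C)=O)cc1 | intermediate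
24 | (2R,3R,4R)-7,8-bis(benzyloxy)-6-{(2S,3R,4S)-7,8-bis(benzyloxy)-2-[4-(benzyloxy)phenyl]-3-hydroxychroman-4-yl}-2-[4-(benzyloxy)phenyl]chromane-3,4-diol | C(c1ccccc1)Oc1ccc([C@H]2Oc3c(cc([C@@H]4c5ccc(OCc6ccccc6)c(OCc6ccccc6)c5O[C@@H](c5ccc(OCc6ccccc6)cc5)[C@@H]4O)c(OCc4ccccc4)c3OCc3ccccc3)[C@@H](O)[C@H]2O)cc1 | intermediate
25 | ent-oritin-(4α→6)-epioritin-4α-ol, (2R,3R,4R)-6-[(2S,3R,4R)-3,7,8-trihydroxy-2-(4-hydroxyphenyl)chroman-4-yl]-2-(4-hydroxyphenyl)chromane-3,4,7,8-tetrol | Oc1ccc([C@H]2Oc3c(cc([C@@H]4c5ccc(O)c(O)c5O[C@@H](c5ccc(O)cc5)[C@@H]4O)c(O)c3O)[C@@H](O)[C@H]2O)cc1 | target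

**Step count.** Total: 21 steps. Longest linear sequence: 14 steps (steps 1–3, 7, 12–16, 17–21).

**Steps most likely to fail**

Step 10. What may go wrong: electrophilic iodination of ring A at C6 in competition with the alkene, and ionisation at benzylic C4 that scrambles the 3,4-cis relationship. The fallback sets out from 11, comes back at 13, and sets both carbinol centres by hydride delivery instead. Hydroboration–oxidation of 11 (BH3·SMe2, THF; then NaOH, H2O2) anti to the 2-aryl group should give the 2,3-trans alcohol (2R,3S)-7,8-bis(benzyloxy)-2-[4-(benzyloxy)phenyl]chroman-3-ol F1. Dess–Martin oxidation should give (2R)-7,8-bis(benzyloxy)-2-[4-(benzyloxy)phenyl]chroman-3-one F2. LiBH(s-Bu)3 at −78 °C should reduce it from the equatorial side to the 2,3-cis alcohol (2R,3R)-7,8-bis(benzyloxy)-2-[4-(benzyloxy)phenyl]chroman-3-ol F3, and acetylation should give (2R,3R)-7,8-bis(benzyloxy)-2-[4-(benzyloxy)phenyl]chroman-3-yl acetate F4. DDQ in wet CH2Cl2 should hydroxylate benzylic C4 trans to the acetoxy group to give (2R,3R,4S)-7,8-bis(benzyloxy)-2-[4-(benzyloxy)phenyl]-4-hydroxychroman-3-yl acetate F5, and Dess–Martin oxidation should give the 2,3-cis ketone (2R,3S)-7,8-bis(benzyloxy)-2-[4-(benzyloxy)phenyl]-4-oxochroman-3-yl acetate F6. NaBH4 with CeCl3·7H2O at −40 °C should then deliver hydride anti to the axial 3-acetoxy group and return the all-cis hydroxy acetate 13.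

Step 17. What may go wrong: the cation from 20 alkylates C6 of ring A of a second molecule of 20 (self-condensation to oligomers) instead of 14, lowering conversion to the dimer. The fallback sets out from 19, comes back at 21, and blocks that position before activation. Bromination of 19 para to O1 (NBS, CH2Cl2, −20 °C) should give (2S,3S,4S)-7,8-bis(benzyloxy)-2-[4-(benzyloxy)phenyl]-6-bromochromane-3,4-diol F7. Thiolysis as in step 16 should give (2S,3R,4R)-4-(benzylsulfanyl)-7,8-bis(benzyloxy)-2-[4-(benzyloxy)phenyl]-6-bromochroman-3-ol F8. Coupling with 14 under AgBF4, now with near-stoichiometric 14, should give the 6-bromo derivative of 21 (bromine on C6 of ring A of the upper unit) F9, and radical hydrodebromination (Bu3SnH, AIBN, toluene, 90 °C) should return 21.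

Step 8. What may go wrong: attack of the doubly ortho-substituted aryloxide at the unsubstituted allyl terminus (linear ether), low enantioselectivity, or re-ionisation of the branched product. The fallback sets out from 5, comes back at 10, and replaces enantioselective by stereospecific etherification. Addition of CH2=CHMgBr to 5 should give racemic 1-[4-(benzyloxy)phenyl]prop-2-en-1-ol F10. Lipase-catalysed kinetic resolution (Novozym 435, vinyl acetate, toluene) should acetylate the R enantiomer and leave (1S)-1-[4-(benzyloxy)phenyl]prop-2-en-1-ol F11. Methyl chloroformate and pyridine should give (1S)-1-[4-(benzyloxy)phenyl]prop-2-en-1-yl methyl carbonate F12. Allylic etherification of phenol 4 catalysed by [Cp*Ru(NCMe)3]PF6 with K2CO3, which is branched-selective and proceeds with net retention, should then give 10.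

**Further compounds**
F1 | step 10 | (2R,3S)-7,8-bis(benzyloxy)-2-[4-(benzyloxy)phenyl]chroman-3-ol | C(c1ccccc1)Oc1ccc([C@H]2Oc3c(ccc(OCc4ccccc4)c3OCc3ccccc3)C[C@@H]2O)cc1
F2 | step 10 | (2R)-7,8-bis(benzyloxy)-2-[4-(benzyloxy)phenyl]chroman-3-one | C(c1ccccc1)Oc1ccc([C@H]2Oc3c(ccc(OCc4ccccc4)c3OCc3ccccc3)CC2=O)cc1
F3 | step 10 | (2R,3R)-7,8-bis(benzyloxy)-2-[4-(benzyloxy)phenyl]chroman-3-ol | C(c1ccccc1)Oc1ccc([C@H]2Oc3c(ccc(OCc4ccccc4)c3OCc3ccccc3)C[C@H]2O)cc1
F4 | step 10 | (2R,3R)-7,8-bis(benzyloxy)-2-[4-(benzyloxy)phenyl]chroman-3-yl acetate | C(c1ccccc1)Oc1ccc([C@H]2Oc3c(ccc(OCc4ccccc4)c3OCc3ccccc3)C[C@H]2OC(C)=O)cc1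
F5 | step 10 | (2R,3R,4S)-7,8-bis(benzyloxy)-2-[4-(benzyloxy)phenyl]-4-hydroxychroman-3-yl acetate | C(c1ccccc1)Oc1ccc([C@H]2Oc3c(ccc(OCc4ccccc4)c3OCc3ccccc3)[C@H](O)[C@H]2OC(C)=O)cc1
F6 | step 10 | (2R,3S)-7,8-bis(benzyloxy)-2-[4-(benzyloxy)phenyl]-4-oxochroman-3-yl acetate | C(c1ccccc1)Oc1ccc([C@H]2Oc3c(ccc(OCc4ccccc4)c3OCc3ccccc3)C(=O)[C@H]2OC(C)=O)cc1
F7 | step 17 | (2S,3S,4S)-7,8-bis(benzyloxy)-2-[4-(benzyloxy)phenyl]-6-bromochromane-3,4-diol | C(c1ccccc1)Oc1ccc([C@@H]2Oc3c(cc(Br)c(OCc4ccccc4)c3OCc3ccccc3)[C@H](O)[C@@H]2O)cc1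
F8 | step 17 | (2S,3R,4R)-4-(benzylsulfanyl)-7,8-bis(benzyloxy)-2-[4-(benzyloxy)phenyl]-6-bromochroman-3-ol | C(c1ccccc1)Oc1ccc([C@@H]2Oc3c(cc(Br)c(OCc4ccccc4)c3OCc3ccccc3)[C@@H](SCc3ccccc3)[C@@H]2O)cc1
F9 | step 17 | 6-bromo derivative of 21 (bromine on C6 of ring A of the upper unit) | C(c1ccccc1)Oc1ccc([C@H]2Oc3c(cc([C@@H]4c5cc(Br)c(OCc6ccccc6)c(OCc6ccccc6)c5O[C@@H](c5ccc(OCc6ccccc6)cc5)[C@H]4O)c(OCc4ccccc4)c3OCc3ccccc3)[C@@H](OC(C)=O)[C@H]2OC(C)=O)cc1
F10 | step 8 | racemic 1-[4-(benzyloxy)phenyl]prop-2-en-1-ol | C=CC(O)c1ccc(OCc2ccccc2)cc1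
F11 | step 8 | (1S)-1-[4-(benzyloxy)phenyl]prop-2-en-1-ol | C(c1ccccc1)Oc1ccc([C@H](C=C)O)cc1
F12 | step 8 | (1S)-1-[4-(benzyloxy)phenyl]prop-2-en-1-yl methyl carbonate | C(c1ccccc1)Oc1ccc([C@H](C=C)OC(=O)OC)cc1
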